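The γ‑lactone is treated as a 2‑methylmalate (citramalate) in disguise. In oxolan‑2‑one numbering (O1, C2 carbonyl, C3, C4, quaternary C5), ring carbon C4 is a former methyl group on C5 and C3 a former diazoacetate carbon. A rhodium‑carbenoid 1,5 C–H insertion of the diazoacetate into that methyl group forms the C3–C4 bond and closes the lactone in one operation, leaving both stereocentres untouched. The precursor, a tertiary‑alcohol diazoacetate, comes from a copper–bis(oxazoline)‑catalysed Mukaiyama aldol of a 12‑bromododecanoate thioester ketene acetal with benzyl pyruvate, which sets both stereocentres. The terminal bromide is finally displaced by 4‑benzyl (R)‑malate, and hydrogenolysis frees the acids.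

Key step: step 7

Assumption: the sense of induction of the copper–bis(oxazoline) pyruvate aldol (syn adduct, (S,S)‑ligand giving the (S)‑carbinol with simple propionate‑type silyl ketene thioacetals) is taken to hold for the long‑chain nucleophile, so the (R,R)‑ligand is used.

Step 1
Reactants: 1 12‑bromododecanoic acid
Product: 2 S‑tert‑butyl 12‑bromododecanethioate
Conditions: t‑BuSH, DCC, DMAP (cat.), CH2Cl2, 0 °C to rt
Reagents that add atoms: 2‑methylpropane‑2‑thiol, CC(C)(C)S
Why: Steglich‑type carbodiimide coupling with DMAP acyl transfer converts the acid into the S‑tert‑butyl thioester needed for the Mukaiyama aldol nucleophile, and the primary bromide is inert to these conditions.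

Step 2
Reactants: 2 S‑tert‑butyl 12‑bromododecanethioate
Product: 4 (Z)‑[12‑bromo‑1‑(tert‑butylsulfanyl)dodec‑1‑en‑1‑yl]oxy(trimethyl)silane, via lithium thioester enolate 3 (not isolated)
Conditions: LDA, THF, −78 °C; then TMSCl, −78 °C to rt
Reagents that add atoms: chlorotrimethylsilane, C[Si](C)(C)Cl
Why: Kinetic deprotonation of the thioester by LDA in THF (cyclic Ireland‑type transition state) gives the enolate with the chain trans to oxygen, which is O‑silylated to the (Z)‑silyl ketene thioacetal, and at −78 °C the enolate should not alkylate the remote bromide.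

Step 3
Reactants: 4 (Z)‑silyl ketene thioacetal; 5 benzyl pyruvate
Product: 7 benzyl (2R,3R)‑13‑bromo‑3‑[(tert‑butylsulfanyl)carbonyl]‑2‑hydroxy‑2‑methyltridecanoate, via aldol trimethylsilyl ether 6 (not isolated)
Conditions: Cu(OTf)2 (10 mol %), (R,R)‑t‑Bu‑box [2,2'‑(propane‑2,2‑diyl)bis((4R)‑4‑tert‑butyl‑4,5‑dihydrooxazole)] (11 mol %), THF, −78 °C; then 1 M HCl, THF, rt
Reagents that add atoms: none
Why: Catalytic enantioselective Mukaiyama aldol addition to a pyruvate ester: the pyruvate chelates the square‑planar divalent copper–bis(oxazoline) Lewis acid through both carbonyl oxygens, a ligand tert‑butyl group shields one ketone face so that the (R,R)‑ligand should set C2 as (R), the open transition state should give the syn adduct and so set C3 as (R), and acid work‑up cleaves the silyl ether.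

Step 4
Reactants: 7 benzyl (2R,3R)‑13‑bromo‑3‑[(tert‑butylsulfanyl)carbonyl]‑2‑hydroxy‑2‑methyltridecanoate
Product: 8 dibenzyl (2R,3R)‑3‑(10‑bromodecyl)‑2‑hydroxy‑2‑methylbutanedioate
Conditions: Hg(OCOCF3)2, BnOH (5 equiv), MeCN, rt
Reagents that add atoms: benzyl alcohol, OCc1ccccc1
Why: Thiophilic activation of the S‑tert‑butyl thioester by divalent mercury followed by acyl transfer to the primary alcohol (metal‑promoted thioester–alcohol exchange) gives the benzyl ester under non‑basic conditions, so neither retro‑aldol cleavage nor epimerisation at C3 is expected, and the excess alcohol should outcompete the hindered tertiary hydroxyl.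

Step 5
Reactants: 8 dibenzyl (2R,3R)‑3‑(10‑bromodecyl)‑2‑hydroxy‑2‑methylbutanedioate
Product: 9 dibenzyl (2R,3R)‑2‑(2‑bromoacetoxy)‑3‑(10‑bromodecyl)‑2‑methylbutanedioate
Conditions: BrCH2COBr, PhNMe2, CH2Cl2, 0 °C to rt
Reagents that add atoms: bromoacetyl bromide, BrCC(Br)=O
Why: O‑Acylation of a tertiary alcohol by an acyl bromide with an aniline base is the standard way to bromoacetates of tertiary alcohols, and no stereocentre is touched.

Step 6
Reactants: 9 dibenzyl (2R,3R)‑2‑(2‑bromoacetoxy)‑3‑(10‑bromodecyl)‑2‑methylbutanedioate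
Product: 11 dibenzyl (2R,3R)‑3‑(10‑bromodecyl)‑2‑(2‑diazoacetoxy)‑2‑methylbutanedioate, via N‑alkylated ditosylhydrazide 10 (not isolated)
Conditions: TsNHNHTs (2 equiv), DBU (5 equiv), THF, 0 °C, short reaction time
Reagents that add atoms: N,N'‑bis(4‑methylbenzenesulfonyl)hydrazine, Cc1ccc(cc1)S(=O)(=O)NNS(=O)(=O)c1ccc(C)cc1
Why: Diazoacetate synthesis from a bromoacetate and N,N'‑ditosylhydrazine: the hydrazide anion is N‑alkylated by the activated α‑bromo ester (much faster than by the remote primary bromide) and DBU then expels two sulfinate groups to leave the diazo group, while the short time at 0 °C should limit base‑induced β‑elimination.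

Step 7
Reactants: 11 dibenzyl (2R,3R)‑3‑(10‑bromodecyl)‑2‑(2‑diazoacetoxy)‑2‑methylbutanedioate
Product: 12 benzyl (2R)‑2‑[(2R)‑1‑(benzyloxy)‑12‑bromo‑1‑oxododecan‑2‑yl]‑5‑oxooxolane‑2‑carboxylate
Conditions: Rh2(OAc)4 (2 mol %), CH2Cl2, reflux, slow addition of 11 by syringe pump, high dilution
Reagents that add atoms: none
Why: Rh2(OAc)4 decomposes the diazo ester with loss of N2 to an electrophilic rhodium carbenoid at the future C3, which inserts through a concerted, asynchronous three‑centre transition state into a C–H bond of the methyl group on the carbinol carbon (future C4) and so forms the C3–C4 bond. The closest known reaction type is the dirhodium‑catalysed intramolecular 1,5 C–H insertion of alkyl diazoacetates that gives γ‑butyrolactones. The oxolan‑2‑one ring closes as a five‑membered ring by 1,5‑insertion, the ring size that ester‑tethered rhodium carbenoids form in preference to four‑ and six‑membered rings. No new stereocentre arises and no bond at C5 or at the side‑chain methine C1′ is broken, so both configurations set in step 3 are retained. The step needs site selectivity among the methyl group, the C1′–H bond (also a five‑membered closure) and the first chain methylene (six‑membered closure): the C1′–H bond is α to an ester carbonyl and hindered and is therefore strongly deactivated towards the electrophilic carbenoid, and the methylene is reached only through the disfavoured six‑membered transition state, which leaves the three methyl hydrogens. Slow addition at high dilution is used to hold back carbene dimerisation, since the methyl C–H bonds are primary and inductively deactivated by the geminal ester.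

Step 8
Reactants: 13 D‑aspartic acid 4‑benzyl ester
Product: 15 (2R)‑4‑(benzyloxy)‑2‑hydroxy‑4‑oxobutanoic acid, via α‑lactone 14 (not isolated)
Conditions: NaNO2, 1 M H2SO4 (aq), 0 °C to rt
Reagents that add atoms: water, O
Why: Diazotisation of an α‑amino acid with retention: the neighbouring carboxylate displaces N2 with inversion to the α‑lactone and water opens it with a second inversion, so the (R) configuration of the D‑aspartate is carried into the (R)‑malate, and the benzyl ester should survive the cold dilute acid.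

Step 9
Reactants: 12 benzyl (2R)‑2‑[(2R)‑1‑(benzyloxy)‑12‑bromo‑1‑oxododecan‑2‑yl]‑5‑oxooxolane‑2‑carboxylate; 15 (2R)‑4‑(benzyloxy)‑2‑hydroxy‑4‑oxobutanoic acid
Product: 17 4‑benzyl 1‑{(11R)‑11‑[(benzyloxy)carbonyl]‑11‑[(2R)‑2‑[(benzyloxy)carbonyl]‑5‑oxooxolan‑2‑yl]undecyl} (2R)‑2‑hydroxybutanedioate, via cesium carboxylate 16 (not isolated)
Conditions: 15, Cs2CO3 (0.5 equiv), DMF, rt; then 12, Bu4NI (cat.), 50 °C
Reagents that add atoms: none
Why: SN2 O‑alkylation of a cesium carboxylate by the primary alkyl bromide (iodide catalysis) forms the ester only at C1 of the malate because C4 is blocked as its benzyl ester, and the mild carboxylate base should leave the lactone, the benzyl esters and all stereocentres untouched.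

Step 10
Reactants: 17 tribenzyl ester
Product: 18 (2R)‑2‑[(1R)‑1‑carboxy‑11‑{[(2R)‑3‑carboxy‑2‑hydroxypropanoyl]oxy}undecyl]‑5‑oxooxolane‑2‑carboxylic acid
Conditions: H2 (1 atm), Pd/C, EtOAc, rt
Reagents that add atoms: none
Why: Catalytic hydrogenolysis of the three benzyl esters over palladium releases the three carboxylic acids under neutral conditions that leave the lactone, the alkyl malate ester and all stereocentres intact.

Compound list
1 | 12‑bromododecanoic acid | OC(=O)CCCCCCCCCCCBr | starting material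
2 | S‑tert‑butyl 12‑bromododecanethioate | CC(C)(C)SC(=O)CCCCCCCCCCCBr | intermediate
3 | lithium (Z)‑12‑bromo‑1‑(tert‑butylsulfanyl)dodec‑1‑en‑1‑olate (not isolated) | [Li+].CC(C)(C)S/C([O-])=C\CCCCCCCCCCBr | intermediate
4 | (Z)‑[12‑bromo‑1‑(tert‑butylsulfanyl)dodec‑1‑en‑1‑yl]oxy(trimethyl)silane | CC(C)(C)S/C(O[Si](C)(C)C)=C\CCCCCCCCCCBr | intermediate
5 | benzyl pyruvate | CC(=O)C(=O)OCc1ccccc1 | starting material
6 | benzyl (2R,3R)‑13‑bromo‑3‑[(tert‑butylsulfanyl)carbonyl]‑2‑methyl‑2‑[(trimethylsilyl)oxy]tridecanoate (not isolated) | BrCCCCCCCCCC[C@@H](C(=O)SC(C)(C)C)[C@@](O[Si](C)(C)C)(C(=O)OCc1ccccc1)C | intermediate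
7 | benzyl (2R,3R)‑13‑bromo‑3‑[(tert‑butylsulfanyl)carbonyl]‑2‑hydroxy‑2‑methyltridecanoate | BrCCCCCCCCCC[C@@H](C(=O)SC(C)(C)C)[C@@](O)(C(=O)OCc1ccccc1)C | intermediate
8 | dibenzyl (2R,3R)‑3‑(10‑bromodecyl)‑2‑hydroxy‑2‑methylbutanedioate | BrCCCCCCCCCC[C@@H](C(=O)OCc1ccccc1)[C@@](O)(C(=O)OCc1ccccc1)C | intermediate
9 | dibenzyl (2R,3R)‑2‑(2‑bromoacetoxy)‑3‑(10‑bromodecyl)‑2‑methylbutanedioate | BrCCCCCCCCCC[C@@H](C(=O)OCc1ccccc1)[C@@](OC(=O)CBr)(C(=O)OCc1ccccc1)C | intermediate
10 | dibenzyl (2R,3R)‑2‑({[1,2‑bis(4‑methylbenzenesulfonyl)hydrazinyl]acetyl}oxy)‑3‑(10‑bromodecyl)‑2‑methylbutanedioate (not isolated) | BrCCCCCCCCCC[C@@H](C(=O)OCc1ccccc1)[C@@](OC(=O)CN(NS(=O)(=O)c1ccc(C)cc1)S(=O)(=O)c1ccc(C)cc1)(C(=O)OCc1ccccc1)C | intermediate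
11 | dibenzyl (2R,3R)‑3‑(10‑bromodecyl)‑2‑(2‑diazoacetoxy)‑2‑methylbutanedioate | BrCCCCCCCCCC[C@@H](C(=O)OCc1ccccc1)[C@@](OC(=O)C=[N+]=[N-])(C(=O)OCc1ccccc1)C | intermediate
12 | benzyl (2R)‑2‑[(2R)‑1‑(benzyloxy)‑12‑bromo‑1‑oxododecan‑2‑yl]‑5‑oxooxolane‑2‑carboxylate | BrCCCCCCCCCC[C@@H](C(=O)OCc1ccccc1)[C@@]1(C(=O)OCc2ccccc2)CCC(=O)O1 | intermediate
13 | D‑aspartic acid 4‑benzyl ester, (2R)‑2‑amino‑4‑(benzyloxy)‑4‑oxobutanoic acid | N[C@H](CC(=O)OCc1ccccc1)C(=O)O | starting material
14 | benzyl [(2S)‑3‑oxooxiran‑2‑yl]acetate (not isolated) | O1[C@@H](CC(=O)OCc2ccccc2)C1=O | intermediate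
15 | (2R)‑4‑(benzyloxy)‑2‑hydroxy‑4‑oxobutanoic acid | O[C@H](CC(=O)OCc1ccccc1)C(=O)O | intermediate
16 | cesium (2R)‑4‑(benzyloxy)‑2‑hydroxy‑4‑oxobutanoate (not isolated) | [Cs+].O[C@H](CC(=O)OCc1ccccc1)C(=O)[O-] | intermediate
17 | 4‑benzyl 1‑{(11R)‑11‑[(benzyloxy)carbonyl]‑11‑[(2R)‑2‑[(benzyloxy)carbonyl]‑5‑oxooxolan‑2‑yl]undecyl} (2R)‑2‑hydroxybutanedioate | O=C(OCc1ccccc1)C[C@@H](O)C(=O)OCCCCCCCCCC[C@@H](C(=O)OCc1ccccc1)[C@@]1(C(=O)OCc2ccccc2)CCC(=O)O1 | intermediate
18 | (2R)‑2‑[(1R)‑1‑carboxy‑11‑{[(2R)‑3‑carboxy‑2‑hydroxypropanoyl]oxy}undecyl]‑5‑oxooxolane‑2‑carboxylic acid | O=C(O)C[C@@H](O)C(=O)OCCCCCCCCCC[C@@H](C(=O)O)[C@@]1(C(=O)O)CCC(=O)O1 | target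

Total step count: 10.
Longest linear sequence: 9 steps (steps 1 to 7, then 9 and 10, from 12‑bromododecanoic acid).

Steps most likely to fail

Step 7 (key step). The methyl C–H bonds are primary and inductively deactivated by the geminal ester, so the carbenoid may react too slowly with them. Carbene dimerisation, carbonyl‑ylide formation with an ester oxygen, or insertion into the chain methylene could then take over. The fallback makes the same C3–C4 bond by ring‑closing metathesis; it sets out from 4 and comes back at 12. Benzyl 2‑oxo‑4‑(trimethylsilyl)but‑3‑ynoate F1 would be made from bis(trimethylsilyl)acetylene and benzyl chlorooxoacetate (AlCl3, CH2Cl2, 0 °C) and used in place of benzyl pyruvate in the copper‑catalysed aldol with 4 under the conditions of step 3. This should give benzyl (2S,3R)‑13‑bromo‑3‑[(tert‑butylsulfanyl)carbonyl]‑2‑hydroxy‑2‑[(trimethylsilyl)ethynyl]tridecanoate F2. C‑Desilylation (Bu4NF, AcOH, THF, 0 °C) would give the terminal alkyne benzyl (2S,3R)‑13‑bromo‑3‑[(tert‑butylsulfanyl)carbonyl]‑2‑ethynyl‑2‑hydroxytridecanoate F3. Semihydrogenation (H2, Pd/CaCO3 poisoned with Pb(OAc)2, quinoline) would give the vinyl carbinol benzyl (2R,3R)‑13‑bromo‑3‑[(tert‑butylsulfanyl)carbonyl]‑2‑ethenyl‑2‑hydroxytridecanoate F4. Acylation with acryloyl chloride (iPr2NEt, DMAP, CH2Cl2) would give benzyl (2R,3R)‑13‑bromo‑3‑[(tert‑butylsulfanyl)carbonyl]‑2‑ethenyl‑2‑(prop‑2‑enoyloxy)tridecanoate F5. Ring‑closing metathesis (second‑generation Grubbs catalyst, toluene, 80 °C) would close the butenolide benzyl (2R)‑2‑[(2R)‑12‑bromo‑1‑(tert‑butylsulfanyl)‑1‑oxododecan‑2‑yl]‑5‑oxo‑2,5‑dihydrofuran‑2‑carboxylate F6 by forming C3=C4. Conjugate reduction with [(Ph3P)CuH]6 (toluene, rt) would give benzyl (2R)‑2‑[(2R)‑12‑bromo‑1‑(tert‑butylsulfanyl)‑1‑oxododecan‑2‑yl]‑5‑oxooxolane‑2‑carboxylate F7. The mercury‑promoted exchange with benzyl alcohol, as in step 4, then returns to 12.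

Step 5. The tertiary hydroxyl is hindered and electron‑poor, so acylation may stall; forcing it risks retro‑aldol cleavage or alkylation of the amine base by the bromoacetate. The fallback sets out from 8 and comes back at 11, bypassing 9 and step 6. Acetylketene generated thermally from 2,2,6‑trimethyl‑4H‑1,3‑dioxin‑4‑one (toluene, 110 °C) acylates hindered tertiary alcohols and should give dibenzyl (2R,3R)‑3‑(10‑bromodecyl)‑2‑methyl‑2‑(3‑oxobutanoyloxy)butanedioate F8. Diazo transfer (4‑acetamidobenzenesulfonyl azide, Et3N, MeCN) would give dibenzyl (2R,3R)‑3‑(10‑bromodecyl)‑2‑(2‑diazo‑3‑oxobutanoyloxy)‑2‑methylbutanedioate F9. Deacetylation with pyrrolidine (CH2Cl2, rt) then gives 11.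

Step 6. The amidine base may trigger β‑elimination of the acyloxy group (E1cB through the acidic C3–H) or cleave the activated bromoacetate before the diazo group has formed. The fallback sets out from 9 and comes back at 11. Selective azide displacement at the α‑bromo ester (NaN3, 1.0 equiv, DMF, 0 °C) would give dibenzyl (2R,3R)‑2‑(2‑azidoacetoxy)‑3‑(10‑bromodecyl)‑2‑methylbutanedioate F10. Phosphine‑mediated azide‑to‑diazo conversion (N‑succinimidyl 3‑(diphenylphosphino)propanoate, THF/H2O, then aqueous NaHCO3) would give 11 through an acyl triazene without strong base.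

Further compounds
F1 | step 7 | benzyl 2‑oxo‑4‑(trimethylsilyl)but‑3‑ynoate | C[Si](C)(C)C#CC(=O)C(=O)OCc1ccccc1
F2 | step 7 | benzyl (2S,3R)‑13‑bromo‑3‑[(tert‑butylsulfanyl)carbonyl]‑2‑hydroxy‑2‑[(trimethylsilyl)ethynyl]tridecanoate | BrCCCCCCCCCC[C@@H](C(=O)SC(C)(C)C)[C@@](O)(C(=O)OCc1ccccc1)C#C[Si](C)(C)C
F3 | step 7 | benzyl (2S,3R)‑13‑bromo‑3‑[(tert‑butylsulfanyl)carbonyl]‑2‑ethynyl‑2‑hydroxytridecanoate | BrCCCCCCCCCC[C@@H](C(=O)SC(C)(C)C)[C@@](O)(C(=O)OCc1ccccc1)C#C
F4 | step 7 | benzyl (2R,3R)‑13‑bromo‑3‑[(tert‑butylsulfanyl)carbonyl]‑2‑ethenyl‑2‑hydroxytridecanoate | BrCCCCCCCCCC[C@@H](C(=O)SC(C)(C)C)[C@@](O)(C(=O)OCc1ccccc1)C=C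
F5 | step 7 | benzyl (2R,3R)‑13‑bromo‑3‑[(tert‑butylsulfanyl)carbonyl]‑2‑ethenyl‑2‑(prop‑2‑enoyloxy)tridecanoate | BrCCCCCCCCCC[C@@H](C(=O)SC(C)(C)C)[C@@](OC(=O)C=C)(C(=O)OCc1ccccc1)C=C
F6 | step 7 | benzyl (2R)‑2‑[(2R)‑12‑bromo‑1‑(tert‑butylsulfanyl)‑1‑oxododecan‑2‑yl]‑5‑oxo‑2,5‑dihydrofuran‑2‑carboxylate | BrCCCCCCCCCC[C@@H](C(=O)SC(C)(C)C)[C@@]1(C(=O)OCc2ccccc2)C=CC(=O)O1
F7 | step 7 | benzyl (2R)‑2‑[(2R)‑12‑bromo‑1‑(tert‑butylsulfanyl)‑1‑oxododecan‑2‑yl]‑5‑oxooxolane‑2‑carboxylate | BrCCCCCCCCCC[C@@H](C(=O)SC(C)(C)C)[C@@]1(C(=O)OCc2ccccc2)CCC(=O)O1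
F8 | step 5 | dibenzyl (2R,3R)‑3‑(10‑bromodecyl)‑2‑methyl‑2‑(3‑oxobutanoyloxy)butanedioate | BrCCCCCCCCCC[C@@H](C(=O)OCc1ccccc1)[C@@](OC(=O)CC(C)=O)(C(=O)OCc1ccccc1)C
F9 | step 5 | dibenzyl (2R,3R)‑3‑(10‑bromodecyl)‑2‑(2‑diazo‑3‑oxobutanoyloxy)‑2‑methylbutanedioate | BrCCCCCCCCCC[C@@H](C(=O)OCc1ccccc1)[C@@](OC(=O)C(=[N+]=[N-])C(C)=O)(C(=O)OCc1ccccc1)C
F10 | step 6 | dibenzyl (2R,3R)‑2‑(2‑azidoacetoxy)‑3‑(10‑bromodecyl)‑2‑methylbutanedioate | BrCCCCCCCCCC[C@@H](C(=O)OCc1ccccc1)[C@@](OC(=O)CN=[N+]=[N-])(C(=O)OCc1ccccc1)C
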